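**Plan**
- Retrosynthesis first cuts the two O–Si bonds at O5 and O7, then C2–C3 of ring C. This opens the flavanone to an aryl diazomethyl ketone whose neighbouring oxygen carries a 4-methoxybenzyl group.
- The cut is possible because C2 bears ring B, one hydrogen and O1, so in the open form it is the benzylic CH2 of a 4-methoxybenzyl aryl ether. C3 lies next to the C4 carbonyl, where a diazo group can be turned into a carbene.
- Earlier cuts: N2 and the C3 carbon from C4, O1–CH2 (ring B), C4–C4a (formyl), C8a–O1 (aryl C–O) and C6–prenyl.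
- Forward: ring A is bought as resorcinol. Prenyl enters by directed lithiation, MOM is exchanged for TIPS, O1 comes from iridium C–H borylation/oxidation, C4 from ortho-formylation, ring B from a Mitsunobu etherification, and C3 from Grignard addition, oxidation and diazo transfer. Ring C closes in the penultimate step and desilylation ends the route.
- The only stereocentre, C2 (S), is set in the ring closure by the chiral dirhodium carboxylate, which selects one of the two enantiotopic benzylic hydrogens. Buffered desilylation preserves it.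

Key step: step 11

In step 11 whichever enantiomer of Rh2(PTTL)4 (PTTL = N-phthaloyl-tert-leucinate) delivers the (S) configuration at C2 is taken. The sense of induction has to be checked on the first run.

**Route**

Step 1
Reactants: 1 resorcinol
Product: 2 1,3-bis(methoxymethoxy)benzene
Conditions: NaH, MOMCl, DMF, 0 °C → rt
Reagents that add atoms: chloromethyl methyl ether, COCCl
Why: Williamson-type O-alkylation of the sodium bis-phenoxide with the reactive alpha-chloro ether should give the bis-acetal, whose two MOM groups later direct lithiation to the carbon between them.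

Step 2
Reactants: 2 1,3-bis(methoxymethoxy)benzene; 3 prenyl bromide (1-bromo-3-methylbut-2-ene)
Product: 5 1,3-bis(methoxymethoxy)-2-(3-methylbut-2-enyl)benzene, via aryllithium 4 (not isolated)
Conditions: n-BuLi, THF, 0 °C; then CuBr·SMe2 (10 mol %), 3, −78 °C → rt
Reagents that add atoms: n-butyllithium, [Li]CCCC (lithium of intermediate 4 only; nothing of it remains in 5)
Why: Directed ortho-metalation places lithium only between the two chelating MOM ethers, and copper-assisted SN2 alkylation at the primary carbon of prenyl bromide should give the linear prenyl group.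

Step 3
Reactants: 5 1,3-bis(methoxymethoxy)-2-(3-methylbut-2-enyl)benzene
Product: 6 2-(3-methylbut-2-enyl)benzene-1,3-diol
Conditions: HCl (3 M aq.), MeOH, 45 °C, stopped at full conversion
Reagents that add atoms: none
Why: Acid-catalysed acetal exchange with methanol (MOM cleavage) is faster than protonation of the trisubstituted alkene, so the diol should be released before cyclisation to a chroman sets in.

Step 4
Reactants: 6 2-(3-methylbut-2-enyl)benzene-1,3-diol
Product: 7 2-(3-methylbut-2-enyl)-1,3-bis(triisopropylsilyloxy)benzene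
Conditions: TIPSCl, imidazole, DMF, rt → 40 °C
Reagents that add atoms: chlorotriisopropylsilane, CC(C)[Si](Cl)(C(C)C)C(C)C
Why: Imidazole-promoted silylation of the phenols should give the bis-silyl ether, and TIPS is chosen because it offers the later carbene no C–H alpha to oxygen and survives the Grignard and enolate steps.

Step 5
Reactants: 7 2-(3-methylbut-2-enyl)-1,3-bis(triisopropylsilyloxy)benzene
Product: 9 4-(3-methylbut-2-enyl)-3,5-bis(triisopropylsilyloxy)phenol, via pinacol boronate 8 (not isolated)
Conditions: [Ir(OMe)(cod)]2 (1.5 mol %), 4,4'-di-tert-butyl-2,2'-bipyridine (3 mol %), B2pin2 (0.7 equiv), hexane, 60 °C; then NaBO3·4H2O, THF/H2O, rt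
Reagents that add atoms: bis(pinacolato)diboron, CC1(C)OB(OC1(C)C)B1OC(C)(C)C(C)(C)O1 (boron of intermediate 8 only); sodium perborate, [Na+].[O-]OB=O (the phenol oxygen)
Why: Iridium-catalysed aromatic C–H borylation (Hartwig–Miyaura type) is sterically controlled and in this 1,2,3-trisubstituted benzene should reach only the C–H flanked by two hydrogens, after which perborate oxidation converts the boronate into the phenol by aryl migration from boron to oxygen.

Step 6
Reactants: 9 4-(3-methylbut-2-enyl)-3,5-bis(triisopropylsilyloxy)phenol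
Product: 10 2-hydroxy-5-(3-methylbut-2-enyl)-4,6-bis(triisopropylsilyloxy)benzaldehyde
Conditions: MgCl2, Et3N, (CH2O)n, MeCN, reflux
Reagents that add atoms: paraformaldehyde (as formaldehyde), C=O
Why: In the magnesium-mediated ortho-formylation of phenols (Casnati–Skattebøl reaction) the magnesium phenoxide delivers formaldehyde only to an ortho carbon and a second formaldehyde oxidises the hydroxymethyl intermediate, and the symmetry of 9 makes both ortho sites give the same aldehyde.

Step 7
Reactants: 10 2-hydroxy-5-(3-methylbut-2-enyl)-4,6-bis(triisopropylsilyloxy)benzaldehyde; 11 4-methoxybenzyl alcohol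
Product: 12 2-(4-methoxybenzyloxy)-5-(3-methylbut-2-enyl)-4,6-bis(triisopropylsilyloxy)benzaldehyde
Conditions: PPh3, DIAD, THF, 0 °C → rt
Reagents that add atoms: none
Why: In this Mitsunobu etherification the hydrogen-bonded salicylaldehyde-type phenol is acidic enough to protonate the betaine and should then displace the oxyphosphonium of the primary benzylic alcohol under neutral conditions that leave the silyl ethers alone.

Step 8
Reactants: 12 2-(4-methoxybenzyloxy)-5-(3-methylbut-2-enyl)-4,6-bis(triisopropylsilyloxy)benzaldehyde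
Product: 13 1-[2-(4-methoxybenzyloxy)-5-(3-methylbut-2-enyl)-4,6-bis(triisopropylsilyloxy)phenyl]ethanol (racemic)
Conditions: MeMgBr, THF, −78 → 0 °C; H2O quench
Reagents that add atoms: methylmagnesium bromide, C[Mg]Br
Why: Grignard 1,2-addition to the aldehyde should give the secondary alcohol as a racemate, which is harmless because the carbinol centre is oxidised away in the next step.

Step 9
Reactants: 13 1-[2-(4-methoxybenzyloxy)-5-(3-methylbut-2-enyl)-4,6-bis(triisopropylsilyloxy)phenyl]ethanol
Product: 14 1-[2-(4-methoxybenzyloxy)-5-(3-methylbut-2-enyl)-4,6-bis(triisopropylsilyloxy)phenyl]ethanone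
Conditions: Dess–Martin periodinane, pyridine, CH2Cl2, 0 °C → rt (crude 13 used directly)
Reagents that add atoms: none
Why: Dess–Martin oxidation under pyridine buffering should convert the secondary benzylic alcohol into the ketone without ionising the electron-rich benzylic position or touching the alkene and the ethers.

Step 10
Reactants: 14 1-[2-(4-methoxybenzyloxy)-5-(3-methylbut-2-enyl)-4,6-bis(triisopropylsilyloxy)phenyl]ethanone
Product: 16 2-diazo-1-[2-(4-methoxybenzyloxy)-5-(3-methylbut-2-enyl)-4,6-bis(triisopropylsilyloxy)phenyl]ethanone, via trifluoroacetyl ketone 15 (not isolated)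
Conditions: LiN(SiMe3)2, THF, −78 °C; CF3CO2CH2CF3; then MsN3, Et3N, H2O (1 equiv), MeCN, rt
Reagents that add atoms: 2,2,2-trifluoroethyl trifluoroacetate, FC(F)(F)COC(=O)C(F)(F)F (trifluoroacetyl group of intermediate 15 only); methanesulfonyl azide, CS(=O)(=O)N=[N+]=[N-] (the two diazo nitrogens)
Why: In this detrifluoroacetylative diazo transfer (a Regitz-type deacylative diazo transfer) Claisen trifluoroacetylation of the kinetic lithium enolate activates the methyl carbon, and the sulfonyl azide should then deliver N2 while the trifluoroacetyl group leaves as the N-acyl sulfonamide.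

Step 11
Reactants: 16 2-diazo-1-[2-(4-methoxybenzyloxy)-5-(3-methylbut-2-enyl)-4,6-bis(triisopropylsilyloxy)phenyl]ethanone
Product: 17 (S)-2-(4-methoxyphenyl)-6-(3-methylbut-2-enyl)-5,7-bis(triisopropylsilyloxy)chroman-4-one
Conditions: Rh2(PTTL)4 (2 mol %) of the enantiomeric series that gives (S)-17, toluene, 0 °C, slow addition of 16
Reagents that add atoms: none
Why: The divalent-rhodium dimer Rh2(PTTL)4 adds to the diazo carbon of 16, N2 departs, and the rhodium-bound electrophilic carbene at the future C3 takes up one benzylic C–H bond of the 4-methoxybenzyl ether in a concerted, asynchronous three-centre event with hydride-shift character, forming C2–C3 and releasing the catalyst. The closest known reaction type is the dirhodium carboxylate-catalysed enantioselective intramolecular C–H insertion of 2-alkoxyaryl diazomethyl ketones into the ether alpha C–H bond to give 2-substituted chroman-4-ones. Ring C closes six-membered by 1,6-insertion (carbene carbon, C4, C4a, C8a, O1, benzylic carbon), because the atom at the usual 1,5-position is the ether oxygen itself. C2 is set by the chiral N-phthaloyl-tert-leucinate ligand sphere, which distinguishes the two enantiotopic benzylic hydrogens, with no substrate stereocentre involved. The step needs C–H insertion to outrun oxonium ylide formation at O1 with 1,2-benzyl shift, attack on the prenyl alkene and reaction at the second ortho oxygen. In the substrate the reacting C–H is doubly activated by O1 and the 4-methoxyphenyl ring, the prenyl group sits meta to the acyl carbon and cannot reach the carbene, the TIPS ether at O5 is shielded and has no alpha C–H, and the bulky carboxylate catalyst in a nonpolar solvent disfavours the ylide.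

Step 12
Reactants: 17 (S)-2-(4-methoxyphenyl)-6-(3-methylbut-2-enyl)-5,7-bis(triisopropylsilyloxy)chroman-4-one
Product: 18 (S)-5,7-dihydroxy-2-(4-methoxyphenyl)-6-(3-methylbut-2-enyl)chroman-4-one
Conditions: Bu4NF, AcOH (1:1), THF, 0 °C → rt
Reagents that add atoms: none
Why: Fluoride-driven cleavage of both aryl silyl ethers should free the phenols, while acetic acid keeps them protonated so that base-induced ring opening to the chalcone, which would racemise C2, is avoided.

**Compound list**

1 | resorcinol | Oc1cccc(O)c1 | starting material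
2 | 1,3-bis(methoxymethoxy)benzene | COCOc1cccc(OCOC)c1 | intermediate
3 | prenyl bromide (1-bromo-3-methylbut-2-ene) | CC(C)=CCBr | starting material
4 | [2,6-bis(methoxymethoxy)phenyl]lithium | [Li]c1c(OCOC)cccc1OCOC | intermediate (not isolated)
5 | 1,3-bis(methoxymethoxy)-2-(3-methylbut-2-enyl)benzene | COCOc1cccc(OCOC)c1CC=C(C)C | intermediate
6 | 2-(3-methylbut-2-enyl)benzene-1,3-diol | Oc1cccc(O)c1CC=C(C)C | intermediate
7 | 2-(3-methylbut-2-enyl)-1,3-bis(triisopropylsilyloxy)benzene | CC(C)=CCc1c(O[Si](C(C)C)(C(C)C)C(C)C)cccc1O[Si](C(C)C)(C(C)C)C(C)C | intermediate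
8 | 2-[4-(3-methylbut-2-enyl)-3,5-bis(triisopropylsilyloxy)phenyl]-4,4,5,5-tetramethyl-1,3,2-dioxaborolane | CC(C)=CCc1c(O[Si](C(C)C)(C(C)C)C(C)C)cc(B2OC(C)(C)C(C)(C)O2)cc1O[Si](C(C)C)(C(C)C)C(C)C | intermediate (not isolated)
9 | 4-(3-methylbut-2-enyl)-3,5-bis(triisopropylsilyloxy)phenol | CC(C)=CCc1c(O[Si](C(C)C)(C(C)C)C(C)C)cc(O)cc1O[Si](C(C)C)(C(C)C)C(C)C | intermediate
10 | 2-hydroxy-5-(3-methylbut-2-enyl)-4,6-bis(triisopropylsilyloxy)benzaldehyde | CC(C)=CCc1c(O[Si](C(C)C)(C(C)C)C(C)C)cc(O)c(C=O)c1O[Si](C(C)C)(C(C)C)C(C)C | intermediate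
11 | 4-methoxybenzyl alcohol | COc1ccc(CO)cc1 | starting material
12 | 2-(4-methoxybenzyloxy)-5-(3-methylbut-2-enyl)-4,6-bis(triisopropylsilyloxy)benzaldehyde | COc1ccc(COc2cc(O[Si](C(C)C)(C(C)C)C(C)C)c(CC=C(C)C)c(O[Si](C(C)C)(C(C)C)C(C)C)c2C=O)cc1 | intermediate
13 | 1-[2-(4-methoxybenzyloxy)-5-(3-methylbut-2-enyl)-4,6-bis(triisopropylsilyloxy)phenyl]ethanol (racemic) | COc1ccc(COc2cc(O[Si](C(C)C)(C(C)C)C(C)C)c(CC=C(C)C)c(O[Si](C(C)C)(C(C)C)C(C)C)c2C(C)O)cc1 | intermediate
14 | 1-[2-(4-methoxybenzyloxy)-5-(3-methylbut-2-enyl)-4,6-bis(triisopropylsilyloxy)phenyl]ethanone | COc1ccc(COc2cc(O[Si](C(C)C)(C(C)C)C(C)C)c(CC=C(C)C)c(O[Si](C(C)C)(C(C)C)C(C)C)c2C(C)=O)cc1 | intermediate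
15 | 4,4,4-trifluoro-1-[2-(4-methoxybenzyloxy)-5-(3-methylbut-2-enyl)-4,6-bis(triisopropylsilyloxy)phenyl]butane-1,3-dione | COc1ccc(COc2cc(O[Si](C(C)C)(C(C)C)C(C)C)c(CC=C(C)C)c(O[Si](C(C)C)(C(C)C)C(C)C)c2C(=O)CC(=O)C(F)(F)F)cc1 | intermediate (not isolated)
16 | 2-diazo-1-[2-(4-methoxybenzyloxy)-5-(3-methylbut-2-enyl)-4,6-bis(triisopropylsilyloxy)phenyl]ethanone | COc1ccc(COc2cc(O[Si](C(C)C)(C(C)C)C(C)C)c(CC=C(C)C)c(O[Si](C(C)C)(C(C)C)C(C)C)c2C(=O)C=[N+]=[N-])cc1 | intermediate
17 | (S)-2-(4-methoxyphenyl)-6-(3-methylbut-2-enyl)-5,7-bis(triisopropylsilyloxy)chroman-4-one | COc1ccc([C@@H]2CC(=O)c3c(cc(O[Si](C(C)C)(C(C)C)C(C)C)c(CC=C(C)C)c3O[Si](C(C)C)(C(C)C)C(C)C)O2)cc1 | intermediate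
18 | (S)-5,7-dihydroxy-2-(4-methoxyphenyl)-6-(3-methylbut-2-enyl)chroman-4-one | COc1ccc([C@@H]2CC(=O)c3c(cc(O)c(CC=C(C)C)c3O)O2)cc1 | target

**Count and risks**

Total step count: 12. Longest linear sequence: 12 steps, from resorcinol through to the target.

Steps most likely to fail, in order:

1. Step 11. The carbene may be captured by the lone pair of the ether oxygen and pass through an oxonium ylide with 1,2-benzyl migration instead of inserting, or the catalyst may distinguish the two benzylic hydrogens poorly.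
   - Fallback: C2 would instead be made by asymmetric aryl addition to a chromone, setting out from ketone 14.
   - DDQ in CH2Cl2/water would remove the 4-methoxybenzyl group to give 1-[2-hydroxy-5-(3-methylbut-2-enyl)-4,6-bis(triisopropylsilyloxy)phenyl]ethanone F1.
   - Heating with N,N-dimethylformamide dimethyl acetal should give (E)-3-(dimethylamino)-1-[2-hydroxy-5-(3-methylbut-2-enyl)-4,6-bis(triisopropylsilyloxy)phenyl]prop-2-en-1-one F2.
   - Catalytic TsOH should close this to 6-(3-methylbut-2-enyl)-5,7-bis(triisopropylsilyloxy)chromen-4-one F3.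
   - Conjugate addition of 4-methoxyphenylboronic acid under Pd(OCOCF3)2, with the enantiomer of the tert-butyl pyridine-oxazoline ligand that leads to the (S) product, would return to the route at 17.

2. Step 5. Iridium boryl or hydride species may engage the prenyl double bond (hydroboration, isomerisation), or borylation of the electron-rich ring may be slow.
   - Fallback: the borylation would be moved ahead of the prenylation, setting out from 2.
   - The same [Ir(OMe)(cod)]2/bipyridine/B2pin2 borylation would give 2-[3,5-bis(methoxymethoxy)phenyl]-4,4,5,5-tetramethyl-1,3,2-dioxaborolane F4 (not isolated), and perborate oxidation would give 3,5-bis(methoxymethoxy)phenol F5.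
   - TBSCl/imidazole would give tert-butyl[3,5-bis(methoxymethoxy)phenoxy]dimethylsilane F6.
   - n-BuLi would lithiate between the two MOM groups to [4-(tert-butyldimethylsilyloxy)-2,6-bis(methoxymethoxy)phenyl]lithium F7, and prenyl bromide 3 with CuBr·SMe2 would give tert-butyl[3,5-bis(methoxymethoxy)-4-(3-methylbut-2-enyl)phenoxy]dimethylsilane F8.
   - HCl in methanol at room temperature would cleave the two acetals to 5-(tert-butyldimethylsilyloxy)-2-(3-methylbut-2-enyl)benzene-1,3-diol F9.
   - TIPSCl/imidazole would give tert-butyldimethyl[4-(3-methylbut-2-enyl)-3,5-bis(triisopropylsilyloxy)phenoxy]silane F10.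
   - KHF2 in methanol would cleave only the unhindered TBS ether and return to the route at 9.

3. Step 6. Formylation at an ortho carbon shielded by the neighbouring TIPS ether may stall, and silyl groups may be lost on prolonged heating with the amine base.
   - Fallback: the formyl group would be introduced by halogen–metal exchange, setting out from 9.
   - NBS in CH2Cl2 at −78 °C would give 2-bromo-4-(3-methylbut-2-enyl)-3,5-bis(triisopropylsilyloxy)phenol F11.
   - Mitsunobu etherification with 11 would give 2-bromo-1-(4-methoxybenzyloxy)-4-(3-methylbut-2-enyl)-3,5-bis(triisopropylsilyloxy)benzene F12.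
   - Bromine–lithium exchange with n-BuLi in THF at −78 °C would give [2-(4-methoxybenzyloxy)-5-(3-methylbut-2-enyl)-4,6-bis(triisopropylsilyloxy)phenyl]lithium F13, and an immediate DMF quench would deliver the aldehyde, rejoining the route at 12.

**Further compounds**

F1 | step 11 | 1-[2-hydroxy-5-(3-methylbut-2-enyl)-4,6-bis(triisopropylsilyloxy)phenyl]ethanone | CC(=O)c1c(O)cc(O[Si](C(C)C)(C(C)C)C(C)C)c(CC=C(C)C)c1O[Si](C(C)C)(C(C)C)C(C)C
F2 | step 11 | (E)-3-(dimethylamino)-1-[2-hydroxy-5-(3-methylbut-2-enyl)-4,6-bis(triisopropylsilyloxy)phenyl]prop-2-en-1-one | CN(C)/C=C/C(=O)c1c(O)cc(O[Si](C(C)C)(C(C)C)C(C)C)c(CC=C(C)C)c1O[Si](C(C)C)(C(C)C)C(C)C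
F3 | step 11 | 6-(3-methylbut-2-enyl)-5,7-bis(triisopropylsilyloxy)chromen-4-one | O=c1ccoc2cc(O[Si](C(C)C)(C(C)C)C(C)C)c(CC=C(C)C)c(O[Si](C(C)C)(C(C)C)C(C)C)c12
F4 | step 5 | 2-[3,5-bis(methoxymethoxy)phenyl]-4,4,5,5-tetramethyl-1,3,2-dioxaborolane | COCOc1cc(OCOC)cc(B2OC(C)(C)C(C)(C)O2)c1
F5 | step 5 | 3,5-bis(methoxymethoxy)phenol | COCOc1cc(O)cc(OCOC)c1
F6 | step 5 | tert-butyl[3,5-bis(methoxymethoxy)phenoxy]dimethylsilane | COCOc1cc(OCOC)cc(O[Si](C)(C)C(C)(C)C)c1
F7 | step 5 | [4-(tert-butyldimethylsilyloxy)-2,6-bis(methoxymethoxy)phenyl]lithium | [Li]c1c(OCOC)cc(O[Si](C)(C)C(C)(C)C)cc1OCOC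
F8 | step 5 | tert-butyl[3,5-bis(methoxymethoxy)-4-(3-methylbut-2-enyl)phenoxy]dimethylsilane | COCOc1cc(O[Si](C)(C)C(C)(C)C)cc(OCOC)c1CC=C(C)C
F9 | step 5 | 5-(tert-butyldimethylsilyloxy)-2-(3-methylbut-2-enyl)benzene-1,3-diol | CC(C)=CCc1c(O)cc(O[Si](C)(C)C(C)(C)C)cc1O
F10 | step 5 | tert-butyldimethyl[4-(3-methylbut-2-enyl)-3,5-bis(triisopropylsilyloxy)phenoxy]silane | CC(C)=CCc1c(O[Si](C(C)C)(C(C)C)C(C)C)cc(O[Si](C)(C)C(C)(C)C)cc1O[Si](C(C)C)(C(C)C)C(C)C
F11 | step 6 | 2-bromo-4-(3-methylbut-2-enyl)-3,5-bis(triisopropylsilyloxy)phenol | CC(C)=CCc1c(O[Si](C(C)C)(C(C)C)C(C)C)cc(O)c(Br)c1O[Si](C(C)C)(C(C)C)C(C)C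
F12 | step 6 | 2-bromo-1-(4-methoxybenzyloxy)-4-(3-methylbut-2-enyl)-3,5-bis(triisopropylsilyloxy)benzene | COc1ccc(COc2cc(O[Si](C(C)C)(C(C)C)C(C)C)c(CC=C(C)C)c(O[Si](C(C)C)(C(C)C)C(C)C)c2Br)cc1
F13 | step 6 | [2-(4-methoxybenzyloxy)-5-(3-methylbut-2-enyl)-4,6-bis(triisopropylsilyloxy)phenyl]lithium | COc1ccc(COc2cc(O[Si](C(C)C)(C(C)C)C(C)C)c(CC=C(C)C)c(O[Si](C(C)C)(C(C)C)C(C)C)c2[Li])cc1
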